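**Retrosynthetic overview**

- Numbering used here: ring C1 (carbon bearing CH2OH)=C2, C3, C4 (stereocentre, R), C5, C6, C7(CH3)=C8 (Z), C9, C10, C11(CH3)=C12 (E), C13, C14; the 6-methylhepta-2,5-dien-2-yl side chain (C1′–C7′) sits on C4.
- Endgame: target ⇐ 1,4-hydrogenation of the ring diene C13=C12–C11(=CH2) ⇐ ester reduction ⇐ closure of the only ring (14-membered carbocycle) at C12–C13 by endo ring-closing enyne metathesis of an acyclic enyne ester. The enabling feature is the ring segment C13H2–C12H=C11(CH3)–C10H2: it is the 1,4-dihydro form of exactly the diene that a C10-bound terminal alkyne (C11≡C12) and a C14-bound vinyl group (C13=CH2) give on metathesis.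
- Enyne ester ⇐ Z-selective Still–Gennari olefination (C1=C2) of a β-branched aldehyde with an α-allyl phosphonate.
- Aldehyde ⇐ Johnson–Claisen rearrangement of an (R)-allylic alcohol (1,3-chirality transfer sets C4 and the E C2′=C3′ olefin) ⇐ Brown allylation and cross-metathesis prenylation of an E-enal.
- Enal ⇐ terminal allylic oxidation of propargylated nerol (nerol supplies the Z C7=C8 olefin).

Key step: step 11

Remark (assumption): "(+)-Ipc2B(allyl)" means the B-allyldiisopinocampheylborane made from (−)-α-pinene; nerol of high Z purity is assumed.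

**Route**

Step 1
Reactants: 1 nerol [(2Z)-3,7-dimethylocta-2,6-dien-1-ol]
Product: 2 neryl bromide [(2Z)-1-bromo-3,7-dimethylocta-2,6-diene]
Conditions: PBr3 (0.4 equiv), Et2O, −10 °C; used without purification
Reagents that add atoms: phosphorus tribromide, BrP(Br)Br
Why: SN2 bromide displacement on the phosphite ester of a primary allylic alcohol at low temperature should keep the 2Z olefin and avoid allylic transposition.

Step 2
Reactants: 2 neryl bromide; 3 triisopropyl(prop-1-yn-1-yl)silane
Product: 5 [(5Z)-6,10-dimethylundeca-5,9-dien-1-yn-1-yl]tri(propan-2-yl)silane, via lithiated silylpropyne 4 (not isolated)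
Conditions: 3, n-BuLi, THF, −20 °C; then 2, −78 → 0 °C
Reagents that add atoms: none
Why: Propargylic lithiation followed by SN2 alkylation of the primary allylic bromide, in which the bulky silyl group should steer the ambident anion to react at its propargylic carbon while the Z olefin is untouched.

Step 3
Reactants: 5 silyl dienyne
Product: 7 (2E,6Z)-2,6-dimethyl-11-[tri(propan-2-yl)silyl]undeca-2,6-dien-10-ynal, via allylic alcohol 6 (not isolated)
Conditions: SeO2 (0.5 equiv), t-BuOOH (3 equiv), salicylic acid (0.1 equiv), CH2Cl2, 0 °C → rt; filtration, then MnO2 (excess), CH2Cl2, rt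
Reagents that add atoms: tert-butyl hydroperoxide, CC(C)(C)OO (oxygen relayed by selenium dioxide, O=[Se]=O)
Why: Riley allylic oxidation (ene reaction, then [2,3]-sigmatropic shift) should attack the E-methyl of the more accessible terminal trisubstituted olefin, and the MnO2 oxidation converges allylic alcohol and aldehyde on the E-enal.

Step 4
Reactants: 7 E-enal
Product: 9 (4R,5E,9Z)-5,9-dimethyl-14-[tri(propan-2-yl)silyl]tetradeca-1,5,9-trien-13-yn-4-ol, via borinate ester 8 (not isolated)
Conditions: (+)-Ipc2B(allyl) (1.3 equiv), Et2O, −78 °C; then 3 M NaOH, 30% H2O2, 0 °C → rt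
Reagents that add atoms: (+)-B-allyldiisopinocampheylborane, C=CCB([C@H]1C[C@H]2C[C@@H]([C@@H]1C)C2(C)C)[C@H]1C[C@H]2C[C@@H]([C@@H]1C)C2(C)C
Why: Brown asymmetric allylboration through a closed chair transition state, in which the (−)-α-pinene-derived reagent should add to the Re face of the α-methyl enal and set the carbinol centre as R (reagent control).

Step 5
Reactants: 9 homoallylic alcohol
Product: 10 (5R,6E,10Z)-2,6,10-trimethyl-15-[tri(propan-2-yl)silyl]pentadeca-2,6,10-trien-14-yn-5-ol
Conditions: Grubbs second-generation catalyst (5 mol %), 2-methyl-2-butene/CH2Cl2 (1:1), 35 °C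
Reagents that add atoms: 2-methyl-2-butene, CC=C(C)C
Why: Olefin cross-metathesis of the only monosubstituted alkene with 2-methyl-2-butene transfers an isopropylidene unit to give the prenyl terminus, while the trisubstituted olefins and the silyl-shielded alkyne should be inert and the carbinol centre is not involved.

Step 6
Reactants: 10 (R)-allylic alcohol
Product: 12 ethyl (3R,6Z)-6-methyl-3-[(2E)-6-methylhepta-2,5-dien-2-yl]-11-[tri(propan-2-yl)silyl]undec-6-en-10-ynoate, via ketene acetal 11 (not isolated)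
Conditions: MeC(OEt)3 (8 equiv), EtCO2H (0.1 equiv), 140 °C, EtOH distilled off
Reagents that add atoms: triethyl orthoacetate, CCOC(C)(OCC)OCC
Why: Johnson–Claisen rearrangement through a chair transition state with the prenyl CH2 substituent equatorial should give the E trisubstituted olefin and transfer the (R)-carbinol configuration suprafacially across the E-allyl unit to the new C–C bond, setting the future ring stereocentre as R.

Step 7
Reactants: 12 silylated ester
Product: 13 ethyl (3R,6Z)-6-methyl-3-[(2E)-6-methylhepta-2,5-dien-2-yl]undec-6-en-10-ynoate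
Conditions: TBAF (1.2 equiv), THF, 0 °C → rt
Reagents that add atoms: none
Why: Fluoride-induced protodesilylation of the alkynylsilane, to which the ester, the olefins and the stereocentre should be inert.

Step 8
Reactants: 13 alkynyl ester
Product: 14 (3R,6Z)-6-methyl-3-[(2E)-6-methylhepta-2,5-dien-2-yl]undec-6-en-10-ynal
Conditions: DIBAL-H (1.1 equiv), CH2Cl2, −78 °C; MeOH, aq. Rochelle salt
Reagents that add atoms: none
Why: DIBAL-H half-reduction of the ester through a low-temperature-stable aluminium hemiacetal, with the stereocentre β to the carbonyl and therefore not epimerisable.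

Step 9
Reactants: 15 methyl 2-[bis(2,2,2-trifluoroethoxy)phosphoryl]acetate; 16 allyl bromide
Product: 18 methyl 2-[bis(2,2,2-trifluoroethoxy)phosphoryl]pent-4-enoate (racemic), via sodium phosphonate 17 (not isolated)
Conditions: NaH (1.0 equiv), THF, 0 °C; then 16 (1.0 equiv), 0 °C → rt
Reagents that add atoms: none
Why: C-alkylation (SN2) of the stabilised phosphonoacetate anion with allyl bromide, with one equivalent of base to limit dialkylation.

Step 10
Reactants: 14 aldehyde; 18 α-allyl phosphonate
Product: 20 methyl (2Z,5R,8Z)-8-methyl-5-[(2E)-6-methylhepta-2,5-dien-2-yl]-2-(prop-2-en-1-yl)trideca-2,8-dien-12-ynoate, via potassium phosphonate 19 (not isolated)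
Conditions: 18, KHMDS (1.15 equiv), 18-crown-6 (3 equiv), THF, −78 °C; then 14, −78 °C
Reagents that add atoms: none
Why: Still–Gennari variant of the Horner–Wadsworth–Emmons olefination, in which the electron-poor phosphonate and the dissociated potassium ion make elimination faster than adduct equilibration and should place CO2Me cis to the chain (2Z); the phosphonate anion is too weak a base to deprotonate the terminal alkyne.

Step 11
Reactants: 20 acyclic enyne ester
Product: 22 methyl (1Z,4R,7Z,12E)-7-methyl-11-methylidene-4-[(2E)-6-methylhepta-2,5-dien-2-yl]cyclotetradeca-1,7,12-triene-1-carboxylate, via acyclic tetraene 21 (not isolated)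
Conditions: Grubbs second-generation catalyst (10 mol %), 1,4-benzoquinone (10 mol %), ethene (1 atm), CH2Cl2 (2 mM), 40 °C; then argon sparge, 40 °C
Reagents that add atoms: ethene, C=C
Why: The Ru methylidene adds to the terminal alkyne (C11≡C12) to give a vinylcarbene that ethene releases as the 2-substituted butadiene 21, and the catalyst then performs ring-closing metathesis between the monosubstituted diene terminus (C12=CH2) and the allyl terminus (C13=CH2), so that the C12–C13 bond is made as the ring closes and ethene leaves. The closest known reaction type is endo-selective macrocyclic ring-closing enyne metathesis under ethene, which gives 1,3-disubstituted dienes in 12- to 16-membered rings. The single ring is closed in the 14-endo mode, with both former alkyne carbons on the ring path and the C11 methylidene exocyclic; no stereocentre is formed and C4 is remote and untouched. The new C12=C13 olefin should be E under these reversible conditions, and its geometry is in any case not carried into the target because C13 becomes sp3 in step 13. The step needs selection of the two terminal π-systems over four trisubstituted olefins and endo over exo closure: the enoate olefin is electronically deactivated, the other trisubstituted olefins are sterically slow, the alkyne and the C7=C8 olefin could only close a four-membered ring, and the monosubstituted diene terminus reacts far faster than the 1,1-disubstituted one. High dilution suppresses oligomerisation and benzoquinone suppresses Ru–H migration of the skipped diene.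

Step 12
Reactants: 22 macrocyclic diene ester
Product: 23 [(1Z,4R,7Z,12E)-7-methyl-11-methylidene-4-[(2E)-6-methylhepta-2,5-dien-2-yl]cyclotetradeca-1,7,12-trien-1-yl]methanol
Conditions: DIBAL-H (2.5 equiv), CH2Cl2, −78 → −40 °C; aq. Rochelle salt
Reagents that add atoms: none
Why: DIBAL-H 1,2-reduction of the α,β-unsaturated ester to the allylic alcohol, which leaves the diene and the isolated olefins untouched and removes the only other conjugated π-system before the hydrogenation.

Step 13
Reactants: 23 macrocyclic dienol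
Product: 24 [(1Z,4R,7Z,11E)-7,11-dimethyl-4-[(2E)-6-methylhepta-2,5-dien-2-yl]cyclotetradeca-1,7,11-trien-1-yl]methanol (target)
Conditions: (η6-naphthalene)Cr(CO)3 (20 mol %), H2 (70 atm), acetone, 45 °C
Reagents that add atoms: none
Why: (Arene)Cr(CO)3-catalysed 1,4-hydrogenation, in which only a conjugated diene that can bind the Cr(CO)3 fragment in its s-cis form is reduced, so both hydrogens go to the diene termini (C13 and the exocyclic CH2) and the new C11=C12 olefin is formed with C13 and the new methyl cis (the E ring olefin), while the isolated trisubstituted olefins should not react.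

**Compound list**

1 | nerol, (2Z)-3,7-dimethylocta-2,6-dien-1-ol | CC(C)=CCC/C(C)=C\CO | starting material
2 | neryl bromide, (2Z)-1-bromo-3,7-dimethylocta-2,6-diene | CC(C)=CCC/C(C)=C\CBr | intermediate
3 | triisopropyl(prop-1-yn-1-yl)silane | CC#C[Si](C(C)C)(C(C)C)C(C)C | starting material
4 | [3-(triisopropylsilyl)prop-2-yn-1-yl]lithium | [Li]CC#C[Si](C(C)C)(C(C)C)C(C)C | intermediate
5 | [(5Z)-6,10-dimethylundeca-5,9-dien-1-yn-1-yl]tri(propan-2-yl)silane | CC(C)=CCC/C(C)=C\CCC#C[Si](C(C)C)(C(C)C)C(C)C | intermediate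
6 | (2E,6Z)-2,6-dimethyl-11-[tri(propan-2-yl)silyl]undeca-2,6-dien-10-yn-1-ol | OC/C(C)=C/CC/C(C)=C\CCC#C[Si](C(C)C)(C(C)C)C(C)C | intermediate
7 | (2E,6Z)-2,6-dimethyl-11-[tri(propan-2-yl)silyl]undeca-2,6-dien-10-ynal | O=C/C(C)=C/CC/C(C)=C\CCC#C[Si](C(C)C)(C(C)C)C(C)C | intermediate
8 | bis(isopinocampheyl)borinate ester of 9 (Ipc groups from (−)-α-pinene) | C=CC[C@@H](OB([C@H]1C[C@H]2C[C@@H]([C@@H]1C)C2(C)C)[C@H]1C[C@H]2C[C@@H]([C@@H]1C)C2(C)C)/C(C)=C/CC/C(C)=C\CCC#C[Si](C(C)C)(C(C)C)C(C)C | intermediate
9 | (4R,5E,9Z)-5,9-dimethyl-14-[tri(propan-2-yl)silyl]tetradeca-1,5,9-trien-13-yn-4-ol | C=CC[C@@H](O)/C(C)=C/CC/C(C)=C\CCC#C[Si](C(C)C)(C(C)C)C(C)C | intermediate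
10 | (5R,6E,10Z)-2,6,10-trimethyl-15-[tri(propan-2-yl)silyl]pentadeca-2,6,10-trien-14-yn-5-ol | CC(C)=CC[C@@H](O)/C(C)=C/CC/C(C)=C\CCC#C[Si](C(C)C)(C(C)C)C(C)C | intermediate
11 | mixed ketene acetal of 10 (1-ethoxyvinyl ether) | CC(C)=CC[C@@H](OC(=C)OCC)/C(C)=C/CC/C(C)=C\CCC#C[Si](C(C)C)(C(C)C)C(C)C | intermediate
12 | ethyl (3R,6Z)-6-methyl-3-[(2E)-6-methylhepta-2,5-dien-2-yl]-11-[tri(propan-2-yl)silyl]undec-6-en-10-ynoate | CC(C)=CC/C=C(\C)[C@@H](CC(=O)OCC)CC/C(C)=C\CCC#C[Si](C(C)C)(C(C)C)C(C)C | intermediate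
13 | ethyl (3R,6Z)-6-methyl-3-[(2E)-6-methylhepta-2,5-dien-2-yl]undec-6-en-10-ynoate | CC(C)=CC/C=C(\C)[C@@H](CC(=O)OCC)CC/C(C)=C\CCC#C | intermediate
14 | (3R,6Z)-6-methyl-3-[(2E)-6-methylhepta-2,5-dien-2-yl]undec-6-en-10-ynal | CC(C)=CC/C=C(\C)[C@@H](CC=O)CC/C(C)=C\CCC#C | intermediate
15 | methyl 2-[bis(2,2,2-trifluoroethoxy)phosphoryl]acetate | COC(=O)CP(=O)(OCC(F)(F)F)OCC(F)(F)F | starting material
16 | allyl bromide | C=CCBr | starting material
17 | sodium salt of 15 | COC(=O)[CH-]P(=O)(OCC(F)(F)F)OCC(F)(F)F.[Na+] | intermediate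
18 | methyl 2-[bis(2,2,2-trifluoroethoxy)phosphoryl]pent-4-enoate (racemic) | COC(=O)C(CC=C)P(=O)(OCC(F)(F)F)OCC(F)(F)F | intermediate
19 | potassium salt of 18 | COC(=O)[C-](CC=C)P(=O)(OCC(F)(F)F)OCC(F)(F)F.[K+] | intermediate
20 | methyl (2Z,5R,8Z)-8-methyl-5-[(2E)-6-methylhepta-2,5-dien-2-yl]-2-(prop-2-en-1-yl)trideca-2,8-dien-12-ynoate | CC(C)=CC/C=C(\C)[C@@H](C/C=C(\C(=O)OC)CC=C)CC/C(C)=C\CCC#C | intermediate
21 | methyl (2Z,5R,8Z)-8-methyl-12-methylidene-5-[(2E)-6-methylhepta-2,5-dien-2-yl]-2-(prop-2-en-1-yl)tetradeca-2,8,13-trienoate | CC(C)=CC/C=C(\C)[C@@H](C/C=C(\C(=O)OC)CC=C)CC/C(C)=C\CCC(=C)C=C | intermediate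
22 | methyl (1Z,4R,7Z,12E)-7-methyl-11-methylidene-4-[(2E)-6-methylhepta-2,5-dien-2-yl]cyclotetradeca-1,7,12-triene-1-carboxylate | CC(C)=CC/C=C(\C)[C@H]1C/C=C(\C(=O)OC)C/C=C/C(=C)CC/C=C(/C)CC1 | intermediate
23 | [(1Z,4R,7Z,12E)-7-methyl-11-methylidene-4-[(2E)-6-methylhepta-2,5-dien-2-yl]cyclotetradeca-1,7,12-trien-1-yl]methanol | CC(C)=CC/C=C(\C)[C@H]1C/C=C(\CO)C/C=C/C(=C)CC/C=C(/C)CC1 | intermediate
24 | [(1Z,4R,7Z,11E)-7,11-dimethyl-4-[(2E)-6-methylhepta-2,5-dien-2-yl]cyclotetradeca-1,7,11-trien-1-yl]methanol | CC(C)=CC/C=C(\C)[C@H]1C/C=C(\CO)CC/C=C(\C)CC/C=C(/C)CC1 | target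

**Step count and risks**

Total steps: 13. Longest linear sequence: 12 (steps 1–8 and 10–13; step 9 prepares the phosphonate).

Steps most likely to fail:

1. Step 11 (ring closure). Intermolecular metathesis (oligomerisation or cyclodimerisation) may outrun ring closure, exo closure through the 1,1-disubstituted diene terminus may compete, or the catalyst may stall as an ester-chelated alkylidene. The fallback sets out from 13 and comes back at 24; it installs the C11 methyl olefin before ring closure and closes the same C12–C13 bond by a Nozaki–Hiyama–Kishi reaction. Water-accelerated Zr-catalysed methylalumination of 13 followed by iodination (Me3Al, Cp2ZrCl2, H2O, CH2Cl2, −23 °C; then I2) would give ethyl (3R,6Z,10E)-11-iodo-6,10-dimethyl-3-[(2E)-6-methylhepta-2,5-dien-2-yl]undeca-6,10-dienoate F1. DIBAL-H at −78 °C would give the corresponding aldehyde F2. Ozonolysis of 18 with acetalising work-up (O3, CH2Cl2–MeOH, −78 °C; TsOH; Me2S) would give methyl 2-[bis(2,2,2-trifluoroethoxy)phosphoryl]-4,4-dimethoxybutanoate F3. Still–Gennari olefination of F2 with F3 would give the Z-enoate acetal F4, and mild acid hydrolysis (PPTS, aqueous acetone) the 2-oxoethyl enoate F5, to be used at once. CrCl2 with catalytic NiCl2 (DMSO–THF, high dilution) would give the macrocyclic C13 allylic alcohol F6 (both epimers usable). Acetylation (Ac2O, DMAP) would give the acetate F7, and Pd(PPh3)4/Bu3SnH, delivering hydride to the less substituted allyl terminus C13, the methyl ester of the target acid F8. DIBAL-H then gives 24.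

2. Step 3 (terminal allylic oxidation). The ene step may not discriminate well enough between the terminal and the internal trisubstituted olefin, and over-oxidation may erode material. The fallback sets out from 5 and comes back at 7; it replaces C–H oxidation by cleavage of the terminal olefin and olefination. NBS in aqueous THF at 0 °C would give the terminal bromohydrin F9, K2CO3 in MeOH the terminal epoxide F10, and periodic acid in THF–Et2O the chain-shortened aldehyde (4Z)-4-methyl-9-[tri(propan-2-yl)silyl]non-4-en-8-ynal F11. Wittig reaction of F11 with the stabilised ylide 2-(triphenylphosphoranylidene)propanal (toluene, 90 °C) should then give the E-enal 7.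

3. Step 13 (1,4-hydrogenation). Binding of the free allylic hydroxyl to the chromium centre may slow turnover and open a Cr–H pathway for migration of the C1=C2 olefin. The fallback sets out from 23 and comes back at 24; it changes the protecting-group plan so that the diene is the only coordinating function. TBSCl/imidazole (DMF) would give the silyl ether of the dienol F12, the same Cr-catalysed 1,4-hydrogenation the silyl ether of the target F13, and TBAF (THF) then 24.

Further compounds
F1 | step 11 | ethyl (3R,6Z,10E)-11-iodo-6,10-dimethyl-3-[(2E)-6-methylhepta-2,5-dien-2-yl]undeca-6,10-dienoate | CC(C)=CC/C=C(\C)[C@@H](CC(=O)OCC)CC/C(C)=C\CC/C(C)=C/I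
F2 | step 11 | (3R,6Z,10E)-11-iodo-6,10-dimethyl-3-[(2E)-6-methylhepta-2,5-dien-2-yl]undeca-6,10-dienal | CC(C)=CC/C=C(\C)[C@@H](CC=O)CC/C(C)=C\CC/C(C)=C/I
F3 | step 11 | methyl 2-[bis(2,2,2-trifluoroethoxy)phosphoryl]-4,4-dimethoxybutanoate | COC(=O)C(CC(OC)OC)P(=O)(OCC(F)(F)F)OCC(F)(F)F
F4 | step 11 | methyl (2Z,5R,8Z,12E)-2-(2,2-dimethoxyethyl)-13-iodo-8,12-dimethyl-5-[(2E)-6-methylhepta-2,5-dien-2-yl]trideca-2,8,12-trienoate | CC(C)=CC/C=C(\C)[C@@H](C/C=C(\C(=O)OC)CC(OC)OC)CC/C(C)=C\CC/C(C)=C/I
F5 | step 11 | methyl (2Z,5R,8Z,12E)-13-iodo-8,12-dimethyl-5-[(2E)-6-methylhepta-2,5-dien-2-yl]-2-(2-oxoethyl)trideca-2,8,12-trienoate | CC(C)=CC/C=C(\C)[C@@H](C/C=C(\C(=O)OC)CC=O)CC/C(C)=C\CC/C(C)=C/I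
F6 | step 11 | methyl (1Z,4R,7Z,11E)-13-hydroxy-7,11-dimethyl-4-[(2E)-6-methylhepta-2,5-dien-2-yl]cyclotetradeca-1,7,11-triene-1-carboxylate (C13 epimers) | CC(C)=CC/C=C(\C)[C@H]1C/C=C(\C(=O)OC)CC(O)/C=C(\C)CC/C=C(/C)CC1
F7 | step 11 | methyl (1Z,4R,7Z,11E)-13-acetoxy-7,11-dimethyl-4-[(2E)-6-methylhepta-2,5-dien-2-yl]cyclotetradeca-1,7,11-triene-1-carboxylate | CC(C)=CC/C=C(\C)[C@H]1C/C=C(\C(=O)OC)CC(OC(C)=O)/C=C(\C)CC/C=C(/C)CC1
F8 | step 11 | methyl (1Z,4R,7Z,11E)-7,11-dimethyl-4-[(2E)-6-methylhepta-2,5-dien-2-yl]cyclotetradeca-1,7,11-triene-1-carboxylate | CC(C)=CC/C=C(\C)[C@H]1C/C=C(\C(=O)OC)CC/C=C(\C)CC/C=C(/C)CC1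
F9 | step 3 | (6Z)-3-bromo-2,6-dimethyl-11-[tri(propan-2-yl)silyl]undec-6-en-10-yn-2-ol (racemic) | CC(C)(O)C(Br)CC/C(C)=C\CCC#C[Si](C(C)C)(C(C)C)C(C)C
F10 | step 3 | 2,2-dimethyl-3-[(3Z)-3-methyl-8-[tri(propan-2-yl)silyl]oct-3-en-7-yn-1-yl]oxirane (racemic) | CC1(C)OC1CC/C(C)=C\CCC#C[Si](C(C)C)(C(C)C)C(C)C
F11 | step 3 | (4Z)-4-methyl-9-[tri(propan-2-yl)silyl]non-4-en-8-ynal | O=CCC/C(C)=C\CCC#C[Si](C(C)C)(C(C)C)C(C)C
F12 | step 13 | tert-butyldimethylsilyl ether of 23 | CC(C)=CC/C=C(\C)[C@H]1C/C=C(\CO[Si](C)(C)C(C)(C)C)C/C=C/C(=C)CC/C=C(/C)CC1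
F13 | step 13 | tert-butyldimethylsilyl ether of 24 | CC(C)=CC/C=C(\C)[C@H]1C/C=C(\CO[Si](C)(C)C(C)(C)C)CC/C=C(\C)CC/C=C(/C)CC1
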